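**Assumption:** the target has no stereocentre or stereogenic axis (it is achiral), so the SMILES defines one compound and no stereocontrol is needed.

## Retrosynthetic overview

1. Target flavone 7 ⇒ open the pyranone at O1–C8a (aryl C–O) and O1–C2 (enol C–O). This leads back to the non-phenolic 1,3-diketone 3, whose A-ring ortho C–H is oxygenated and closed in one pot.
2. Diketone 3 ⇒ crossed Claisen disconnection between 2,3,4-trimethoxyacetophenone 1 and methyl 3-hydroxy-4,5-dimethoxybenzoate 2.
3. Ring order: rings A and B are bought intact; ring C (the pyranone) is the only ring formed, in the last step.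

## Route

Step 1
Reactants: 1 1-(2,3,4-trimethoxyphenyl)ethanone; 2 methyl 3-hydroxy-4,5-dimethoxybenzoate
Product: 3 1-(3-hydroxy-4,5-dimethoxyphenyl)-3-(2,3,4-trimethoxyphenyl)propane-1,3-dione
Conditions: LiHMDS (4 equiv), THF, −78 °C to 50 °C; then 1 M HCl
Reagents that add atoms: none
Why: Crossed Claisen condensation: the lithium enolate of 1 acylates the non-enolisable ester 2 (its phenoxide is meta to the ester, so it does not deactivate it by resonance), and irreversible deprotonation of the β-diketone product drives the reaction; no stereocentre is formed.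

Step 2
Reactants: 3 1-(3-hydroxy-4,5-dimethoxyphenyl)-3-(2,3,4-trimethoxyphenyl)propane-1,3-dione
Product: 7 2-(3-hydroxy-4,5-dimethoxyphenyl)-5,6,7-trimethoxy-4H-chromen-4-one, via B-ring trifluoroacetate 4 (not isolated), via bis-trifluoroacetate 5 (not isolated), via hydroxy-diketone 6 (not isolated)
Conditions: Pd(TFA)2 (10 mol%), K2S2O8 (1.5 equiv), TFA/TFAA 9:1, sealed tube, 50 °C; then H2O, 70 °C
Reagents that add atoms: trifluoroacetic acid, OC(=O)C(F)(F)F (its trifluoroacetate oxygen becomes ring oxygen O1; the CF3CO group is lost on hydrolysis)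
Why: Proposed new method: a ketone-directed ortho-C–H oxygenation/cyclodehydration cascade on an enolised 1,3-diaryl-1,3-diketone. TFAA first masks the B-ring phenol as the electron-poor trifluoroacetate 4. The A-ring carbonyl then directs electrophilic palladation to the only ortho C–H (C6, unhindered and para to the 3-OMe), whereas both B-ring ortho C–H bonds are flanked by oxygen substituents. Persulfate oxidises the five-membered palladacycle to Pd(IV), and C–O reductive elimination gives aryl trifluoroacetate 5. Added water cleaves both trifluoroacetates, and hot TFA closes phenol 6 onto the distal carbonyl and dehydrates to the pyranone, whose C5-OMe blocks any further carbonyl-directed oxidation. No stereocentre is formed. The closest known reaction types are Pd(II)/Pd(IV) ketone-directed ortho-hydroxylation of simple aryl ketones in TFA/TFAA with persulfate, and the acid cyclodehydration of o-hydroxyaryl 1,3-diketones (last stage of the Baker–Venkataraman flavone synthesis).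

## Compound list

1 | 1-(2,3,4-trimethoxyphenyl)ethanone (2',3',4'-trimethoxyacetophenone) | CC(=O)c1ccc(OC)c(OC)c1OC | starting material
2 | methyl 3-hydroxy-4,5-dimethoxybenzoate | COC(=O)c1cc(O)c(OC)c(OC)c1 | starting material
3 | 1-(3-hydroxy-4,5-dimethoxyphenyl)-3-(2,3,4-trimethoxyphenyl)propane-1,3-dione (drawn as diketo form; largely enolised) | COc1ccc(C(=O)CC(=O)c2cc(O)c(OC)c(OC)c2)c(OC)c1OC | intermediate
4 | 1-[3,4-dimethoxy-5-(trifluoroacetoxy)phenyl]-3-(2,3,4-trimethoxyphenyl)propane-1,3-dione | COc1ccc(C(=O)CC(=O)c2cc(OC)c(OC)c(OC(=O)C(F)(F)F)c2)c(OC)c1OC | intermediate (not isolated)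
5 | 1-[3,4-dimethoxy-5-(trifluoroacetoxy)phenyl]-3-[2,3,4-trimethoxy-6-(trifluoroacetoxy)phenyl]propane-1,3-dione | COc1cc(OC(=O)C(F)(F)F)c(C(=O)CC(=O)c2cc(OC)c(OC)c(OC(=O)C(F)(F)F)c2)c(OC)c1OC | intermediate (not isolated)
6 | 1-(3-hydroxy-4,5-dimethoxyphenyl)-3-(6-hydroxy-2,3,4-trimethoxyphenyl)propane-1,3-dione | COc1cc(O)c(C(=O)CC(=O)c2cc(O)c(OC)c(OC)c2)c(OC)c1OC | intermediate (not isolated)
7 | 2-(3-hydroxy-4,5-dimethoxyphenyl)-5,6,7-trimethoxy-4H-chromen-4-one (3'-hydroxy-5,6,7,4',5'-pentamethoxyflavone) | COc1cc(-c2cc(=O)c3c(OC)c(OC)c(OC)cc3o2)cc(O)c1OC | target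

## Step count and risks

Total step count: 2. Longest linear sequence: 2.

The route has only two steps, so both are ranked; there is no third.

**1. Step 2 (the proposed new step; most likely to fail).** Possible failure modes:
- the enolised diketone binds Pd as an O,O-chelate and shuts down C–H activation;
- persulfate oxidises the active methylene or the electron-rich rings;
- oxygenation competes on the B ring.

Fallback by known chemistry: this sets out from 2. It is condensed under the same LiHMDS Claisen conditions (5 equiv, THF, −78 °C to reflux) with purchased 1-(6-hydroxy-2,3,4-trimethoxyphenyl)ethanone F3, so the ring oxygen is bought rather than installed. This gives the o-hydroxy diketone 6, now isolated, which is where the fallback comes back to the route. Closure of 6 with catalytic H2SO4 in AcOH at 100 °C (classical cyclodehydration) gives 7.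

**2. Step 1.** Possible failure modes: the phenoxide form of 2 may be too sluggish or insoluble as an acyl acceptor, and self-aldol of 1 may compete.

Fallback: this sets out from 2. It is first protected with MOMCl and i-Pr2NEt in CH2Cl2 to give methyl 3,4-dimethoxy-5-(methoxymethoxy)benzoate F1. F1 undergoes the Claisen condensation with 1 (LiHMDS 2.2 equiv, THF) as a neutral, fully soluble ester to give 1-[3,4-dimethoxy-5-(methoxymethoxy)phenyl]-3-(2,3,4-trimethoxyphenyl)propane-1,3-dione F2. Removal of the MOM group with HCl in MeOH at 50 °C returns to the route at 3.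

## Further compounds

F1 | step 1 | methyl 3,4-dimethoxy-5-(methoxymethoxy)benzoate | COCOc1cc(C(=O)OC)cc(OC)c1OC
F2 | step 1 | 1-[3,4-dimethoxy-5-(methoxymethoxy)phenyl]-3-(2,3,4-trimethoxyphenyl)propane-1,3-dione | COCOc1cc(C(=O)CC(=O)c2ccc(OC)c(OC)c2OC)cc(OC)c1OC
F3 | step 2 | 1-(6-hydroxy-2,3,4-trimethoxyphenyl)ethanone (purchased) | CC(=O)c1c(O)cc(OC)c(OC)c1OC
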